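## Structural features

The target is an achiral tridepside. It has three benzene rings (A, B, C), each a 6-methyl-2,4-dioxygenated benzoyl unit, joined in a line by two aryl ester links: the carboxyl carbon of ring C is bound to O4 of ring B, and the carboxyl carbon of ring B to O4 of ring A, which ends in a methyl ester. There is no stereocentre and no alkene geometry, so the problem is one of regiochemistry and chemoselectivity. On rings A and B the oxygen next to the carboxyl (O2) is methylated and the para oxygen (O4) is acylated, while on ring C both oxygens are free phenols. The two aryl ester links are activated esters that hydroxide, alkoxides, amines or free phenoxides can cleave or scramble, and the ring C resorcinol must be masked until the end. Each acyl carbon is flanked by two ortho substituents, so every ester-forming step is sterically hindered. The real difficulty is therefore to tell apart the two 1,3-related oxygens of ring B and to make two hindered aryl esters one after the other without disturbing the first. The key step exploits ring B: its C1 carboxyl, C2 and C4 oxygens and C6 methyl are the substitution pattern of a 6-methyl-2,4-dioxocyclohexane-1-carboxylate, assembled through the ring bonds C1-C6 and C3-C4. In that dihydro ring O4 is an exposed vinylogous-acid oxygen, whereas O2 is tied to the neighbouring ester.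

## Logic of the disconnections

17 to 16: the two benzyl-oxygen bonds on ring C are cut. Ring C must carry masked phenols through every acylation, and benzyl ethers fall under neutral hydrogenolysis, which leaves aryl esters alone. The skeleton is unchanged, but the end-game becomes one mild step. The demand is that 16 holds no other reducible group, so the allyl group must be gone before this point.

16 to 12 and 15: the ester bond between the ring B carboxyl carbon and O4 of ring A is cut. This is the convergent cut; 15 has a single free hydroxyl, so no selectivity question arises. The forward step must acylate a phenol with a di-ortho-substituted acid without touching the B-C ester or the benzyl ethers, which points to acylium-type activation rather than base.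

15 to 14 to 5 (through 13): the O4-benzyl bond, then the O2-methyl and O4-benzyl bonds are cut. 5 already holds the whole carbon skeleton of ring A. The forward sequence relies on the acidity gap between the free 4-hydroxyl and the hydrogen-bonded 2-hydroxyl, so the first alkylation must stop cleanly at O4.

12 to 11: the oxygen-allyl bond of the ring B ester is cut. The carboxyl has to travel masked through acylation, oxidation and methylation, and must be freed without hydroxide or hydrogen. The forward step therefore needs allyl transfer on zerovalent palladium with a non-basic acceptor.

11 to 10: the O2-methyl bond is cut. Once ring C sits on O4, only one phenol remains on ring B, so methylation needs no selectivity. The demand is that a hydrogen-bonded phenol be alkylated under base mild enough to spare the aryl ester.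

10 to 9: the arene is traced back to its 5,6-dihydro form. This reveals the enone and keto ester functions in which O2 and O4 differ chemically. The forward dehydrogenation must tolerate an allyl ester, benzyl ethers and an enol ester.

9 to 4 and 8: the bond between O4 and the ring C acyl carbon is cut. Ring C is attached while O4 is the accessible enol oxygen. The forward step must be O-acylation at O4, not at O2 and not at C3.

8 to 7 to 6 to 5: the acyl chloride bond, the methyl ester and the two benzyl ethers are cut in turn. This leads ring C back to the same commercial ester as ring A; the demand is hydrolysis of a hindered ester.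

4 to 1 and 2 (through 3): the ring bonds C3-C4 and C1-C6 are cut. Two commercial four-carbon esters then supply all six ring carbons with the carboxyl, both oxygens and the methyl in place. The forward step requires conjugate addition before condensation, C-acylation in the closure and survival of the allyl ester.

## Other disconnections considered

Alternative 1: The cut concerns ring A only, removing the C6-CH3 and C1-carboxyl bonds to leave the fluoroarene A1 (1-fluoro-3-methoxy-5-(triisopropylsilyloxy)benzene).
- Forward step: A1 would be lithiated between fluorine and methoxy and lose LiF to the aryne A2. A methyl Grignard reagent would add at the aryne carbon remote from the methoxy group, and the arylmagnesium would be trapped by a methyl haloformate to give A3; desilylation of A3 would lead to 15.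
- In favour: the 2-methoxy/4-oxygen pattern comes from the starting arene, so no selective alkylation of a resorcinol is needed. On this point it equals or betters the chosen plan. The regiochemistry of addition to a 3-alkoxyaryne is dependable, and three contiguous substituents are set in one flask.
- Against: lithiation between the methoxy and silyloxy groups can compete. The arylmagnesium to be acylated is flanked on both sides, and surplus Grignard reagent consumes the trapping agent. It needs cryogenic organometallic handling.
- Comparison: structurally it addresses the easiest ring, which the chosen plan reaches in two steps from 5; A1 would need its own preparation, so nothing is saved. Mechanistically it is a kinetically controlled organometallic cascade, against a condensation drawn to a thermodynamic sink. Applied to ring B with an allyl haloformate it would draw level with steps 1 and 4 to 6 in count but not beat them, and the two ester links would still have to be made as in the chosen plan.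

Alternative 2: The cut removes the ring B bonds C1-C2 and C5-C6.
- Forward step: the but-2-ynoate ester A4 of the ring A phenol would undergo a [4+2] cycloaddition with the diene A5. The nucleophilic CH2 terminus of A5 would bond to the methyl-bearing alkyne carbon. Elimination of one methoxy group as the alcohol and loss of silicon would give the didepside A6 with O2 methylated and O4 free.
- In favour: ring B arrives aromatic with its two oxygens already differentiated, so neither dehydrogenation nor selective alkylation is needed. The hindered B-A ester is replaced by an unhindered acylation of 15 with a butynoic acid derivative, which is better than step 10 of the chosen plan. A6 needs only acylation by 7 and hydrogenolysis, so the count would be about two steps lower.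
- Against: but-2-ynoates are weak dienophiles, since the methyl group hinders the reacting carbon and lowers its electrophilicity. Heating is therefore needed, under which the ketene acetal A5 can decompose or transfer silicon. The aryl ester in A4 is an activated ester open to attack by A5 or by the liberated alcohol. A5 must be prepared and kept dry.
- Comparison: structurally both routes build ring B de novo, the alternative directly on ring A. Mechanistically the alternative depends on a sluggish cycloaddition of two sensitive partners, the chosen plan on a robust condensation. On step economy the alternative is shorter.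

Alternative 3: The cut removes the bond from ring B C1 to its carbonyl carbon and the bond from that carbon to O4 of ring A.
- Forward step: the aryl iodide A7, already carrying protected ring C on O4, would add to zerovalent palladium, insert carbon monoxide A8 and be captured by 15 to give A9, which is identical with 16.
- In favour: it is the most convergent union, needs no free hindered acid and no allyl ester, and reaches the same penultimate compound, so the end-game is equal. The deallylation is saved and the count to the ring B-ring C fragment would be lower.
- Against: the iodine in A7 lies between methoxy and methyl, so carbon monoxide insertion and attack of a weakly nucleophilic phenoxide on the crowded aroylpalladium are slow, and reduction or direct aryl ether formation can compete. The base needed can exchange the aryl ester already present in A7. Making A7 shifts the regiochemical problem to an iodination of its phenolic precursor at the most crowded position.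
- Comparison: structurally the alternative takes ring B from an arene and must impose the substitution pattern by electrophilic substitution, whereas the annulation fixes it by construction. Mechanistically it depends on a demanding catalytic carbonylation of a di-ortho-substituted halide, against classical polar steps. On step economy it is shorter on paper.

Key step: step 1

Assumption: 4 and 9 are written as keto tautomers although they should exist largely as enols; their sp3 centres C1 and C6 are racemic and epimerizable and are erased in step 5, so no configuration is assigned. Ring positions are numbered from the carboxyl-bearing carbon (C1), with oxygens at C2 and C4 and the methyl at C6.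

## Route

Step 1
Reactants: 1 allyl acetoacetate (prop-2-en-1-yl 3-oxobutanoate); 2 methyl crotonate (methyl (E)-but-2-enoate)
Product: 4 allyl 6-methyl-2,4-dioxocyclohexane-1-carboxylate, via Michael adduct 3 (not isolated)
Conditions: NaH (1.05 equiv), allyl alcohol, 0 °C (gives NaOCH2CH=CH2); 1, then 2, 80 °C; 1 M HCl, 0 °C
Reagents that add atoms: none
Why: The sodium enolate of 1, a soft doubly stabilized carbanion, adds 1,4 to 2 and forms the C1-C6 bond of the Michael adduct 3. Proton transfer within 3 then provides a small equilibrium share of the acetyl-methyl enolate, which attacks the former crotonate ester carbonyl and expels alkoxide, forming C3-C4 in a Dieckmann (intramolecular Claisen) condensation. The closest known reaction type is the classical Michael addition-Dieckmann annulation of acetoacetates with crotonates to dihydroorsellinates. The one ring is closed in the favoured 6-(enolendo)-exo-trig mode, whereas closure from the C1 carbanion would need a four-membered ring. The sp3 centres C1 and C6 form without control as a racemic, epimerizable mixture, and none is needed because both become sp2 in step 5. Conjugate addition before condensation is secured by the softness of the 1,3-dicarbonyl carbanion and by the intramolecularity of the Claisen step. C-acylation over O-acylation is secured thermodynamically: an enol lactone from O-attack is reopened by alkoxide, while 4 is a vinylogous acid and leaves all equilibria as its sodium salt. Allyl alcohol as solvent makes any ester exchange at the retained carboxyl degenerate, so the allyl ester survives.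

Step 2
Reactants: 5 methyl orsellinate (methyl 2,4-dihydroxy-6-methylbenzoate)
Product: 6 methyl 2,4-bis(benzyloxy)-6-methylbenzoate
Conditions: BnBr (2.4 equiv), K2CO3, DMF, 60 °C
Reagents that add atoms: benzyl bromide, BrCc1ccccc1
Why: Williamson etherification; with excess halide in warm DMF both the free and the hydrogen-bonded phenol should be alkylated, and the hindered methyl ester is inert to carbonate.

Step 3
Reactants: 6 methyl 2,4-bis(benzyloxy)-6-methylbenzoate
Product: 7 2,4-bis(benzyloxy)-6-methylbenzoic acid
Conditions: KOH, DMSO-H2O (4:1), 90 °C; then 1 M HCl
Reagents that add atoms: potassium hydroxide, [K+].[OH-]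
Why: Saponification of a di-ortho-substituted benzoate needs poorly solvated hydroxide and heat, which aqueous DMSO provides; benzyl aryl ethers are stable to base.

Step 4
Reactants: 7 2,4-bis(benzyloxy)-6-methylbenzoic acid; 4 allyl 6-methyl-2,4-dioxocyclohexane-1-carboxylate
Product: 9 allyl 4-{[2,4-bis(benzyloxy)-6-methylbenzoyl]oxy}-6-methyl-2-oxocyclohex-3-ene-1-carboxylate, via acid chloride 8 (not isolated)
Conditions: (COCl)2, DMF (cat.), CH2Cl2, 0 to 20 °C, evaporate; then 4, Et3N, CH2Cl2, 0 °C
Reagents that add atoms: none
Why: Acid chloride formation through the Vilsmeier-type chloroiminium, then enol ester formation from a cyclic 1,3-dione and an acyl chloride. The triethylammonium salt of the vinylogous acid 4 should react at O4, because O2 is crowded by the C1 ester and C6 methyl and is hydrogen-bonded to the ester. Leaving out acyl-transfer catalysts and the di-ortho-substituted aroyl group should suppress O-to-C acyl migration.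

Step 5
Reactants: 9 allyl 4-{[2,4-bis(benzyloxy)-6-methylbenzoyl]oxy}-6-methyl-2-oxocyclohex-3-ene-1-carboxylate
Product: 10 allyl 4-{[2,4-bis(benzyloxy)-6-methylbenzoyl]oxy}-2-hydroxy-6-methylbenzoate
Conditions: DDQ (1.2 equiv), 1,4-dioxane, 80 °C
Reagents that add atoms: none
Why: DDQ dehydrogenation of a 2-oxocyclohex-3-ene-1-carboxylate to a salicylate. The chelated C1=C2 enol of 9 is a dienol from which DDQ abstracts hydride at C5 or C6, and proton loss aromatizes the ring. The product arene carries an ester and an acyloxy group and should resist further oxidation, and the allyl ester and benzyl aryl ethers are inert to DDQ under these conditions.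

Step 6
Reactants: 10 allyl 4-{[2,4-bis(benzyloxy)-6-methylbenzoyl]oxy}-2-hydroxy-6-methylbenzoate
Product: 11 allyl 4-{[2,4-bis(benzyloxy)-6-methylbenzoyl]oxy}-2-methoxy-6-methylbenzoate
Conditions: MeI (excess), K2CO3, acetone, reflux
Reagents that add atoms: iodomethane, CI
Why: Williamson methylation of the only phenol present. The aryl ester carbonyl is shielded by its flanking benzyloxy and methyl groups against phenoxide or carbonate, and no intramolecular acyl shift is possible between the meta-related O4 and O2.

Step 7
Reactants: 11 allyl 4-{[2,4-bis(benzyloxy)-6-methylbenzoyl]oxy}-2-methoxy-6-methylbenzoate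
Product: 12 4-{[2,4-bis(benzyloxy)-6-methylbenzoyl]oxy}-2-methoxy-6-methylbenzoic acid
Conditions: Pd(PPh3)4 (3 mol %), 4-MeC6H4SO2Na (1.2 equiv), THF-MeOH, 20 °C; then 1 M HCl
Reagents that add atoms: none
Why: Tsuji-Trost deallylation: zerovalent palladium ionizes the oxygen-allyl bond, so hindrance at the carbonyl is irrelevant, and the sulfinate takes the allyl group as a sulfone. The medium is neutral and non-nucleophilic, so the aryl ester and benzyl ethers should remain intact.

Step 8
Reactants: 5 methyl orsellinate (methyl 2,4-dihydroxy-6-methylbenzoate)
Product: 14 methyl 4-(benzyloxy)-2-methoxy-6-methylbenzoate, via mono-benzyl ether 13 (not isolated)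
Conditions: BnBr (1.0 equiv), K2CO3, DMF, 20 °C; then MeI (excess), 50 °C
Reagents that add atoms: benzyl bromide, BrCc1ccccc1; iodomethane, CI
Why: Sequential Williamson alkylation in one flask. The more acidic, non-chelated 4-hydroxyl para to the ester should take the single equivalent of benzyl bromide to give 13, and the hydrogen-bonded 2-hydroxyl is then methylated on warming with excess iodomethane.

Step 9
Reactants: 14 methyl 4-(benzyloxy)-2-methoxy-6-methylbenzoate
Product: 15 methyl 4-hydroxy-2-methoxy-6-methylbenzoate
Conditions: H2 (1 atm), Pd/C (10% Pd on carbon), EtOAc, 20 °C
Reagents that add atoms: none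
Why: Hydrogenolysis of a benzyl aryl ether; the methyl ester and methyl ether are inert.

Step 10
Reactants: 12 4-{[2,4-bis(benzyloxy)-6-methylbenzoyl]oxy}-2-methoxy-6-methylbenzoic acid; 15 methyl 4-hydroxy-2-methoxy-6-methylbenzoate
Product: 16 methyl 4-[(4-{[2,4-bis(benzyloxy)-6-methylbenzoyl]oxy}-2-methoxy-6-methylbenzoyl)oxy]-2-methoxy-6-methylbenzoate
Conditions: (CF3CO)2O, toluene, 20 °C
Reagents that add atoms: none
Why: Trifluoroacetic anhydride-mediated esterification, the standard depside coupling. The mixed anhydride of the electron-rich, di-ortho-substituted acid 12 ionizes to an acylium ion, which ortho substituents do not slow, and this acylates the single phenol of 15. The existing aryl ester and the benzyl ethers should tolerate the acidic medium at room temperature.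

Step 11
Reactants: 16 methyl 4-[(4-{[2,4-bis(benzyloxy)-6-methylbenzoyl]oxy}-2-methoxy-6-methylbenzoyl)oxy]-2-methoxy-6-methylbenzoate
Product: 17 methyl 4-({4-[(2,4-dihydroxy-6-methylbenzoyl)oxy]-2-methoxy-6-methylbenzoyl}oxy)-2-methoxy-6-methylbenzoate (CNP0514431.0)
Conditions: H2 (1 atm), Pd/C (10% Pd on carbon), EtOAc, 20 °C
Reagents that add atoms: none
Why: Neutral hydrogenolysis of the two benzyl aryl ethers; both aryl esters, the methyl ester and the methyl ethers are inert, and no stereocentre is involved.

## Compound list

1 | allyl acetoacetate (prop-2-en-1-yl 3-oxobutanoate) | CC(=O)CC(=O)OCC=C | starting material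
2 | methyl crotonate (methyl (E)-but-2-enoate) | C/C=C/C(=O)OC | starting material
3 | 5-methyl 1-(prop-2-en-1-yl) 2-acetyl-3-methylpentanedioate (Michael adduct, racemic diastereomer mixture) | CC(=O)C(C(C)CC(=O)OC)C(=O)OCC=C | intermediate (not isolated)
4 | allyl 6-methyl-2,4-dioxocyclohexane-1-carboxylate (racemic, configurationally labile, largely enolized) | CC1CC(=O)CC(=O)C1C(=O)OCC=C | intermediate
5 | methyl orsellinate (methyl 2,4-dihydroxy-6-methylbenzoate) | COC(=O)c1c(C)cc(O)cc1O | starting material
6 | methyl 2,4-bis(benzyloxy)-6-methylbenzoate | COC(=O)c1c(C)cc(OCc2ccccc2)cc1OCc1ccccc1 | intermediate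
7 | 2,4-bis(benzyloxy)-6-methylbenzoic acid | OC(=O)c1c(C)cc(OCc2ccccc2)cc1OCc1ccccc1 | intermediate
8 | 2,4-bis(benzyloxy)-6-methylbenzoyl chloride | ClC(=O)c1c(C)cc(OCc2ccccc2)cc1OCc1ccccc1 | intermediate (not isolated)
9 | allyl 4-{[2,4-bis(benzyloxy)-6-methylbenzoyl]oxy}-6-methyl-2-oxocyclohex-3-ene-1-carboxylate (racemic, epimerizable at C1) | C=CCOC(=O)C1C(C)CC(OC(=O)c2c(C)cc(OCc3ccccc3)cc2OCc2ccccc2)=CC1=O | intermediate
10 | allyl 4-{[2,4-bis(benzyloxy)-6-methylbenzoyl]oxy}-2-hydroxy-6-methylbenzoate | C=CCOC(=O)c1c(C)cc(OC(=O)c2c(C)cc(OCc3ccccc3)cc2OCc2ccccc2)cc1O | intermediate
11 | allyl 4-{[2,4-bis(benzyloxy)-6-methylbenzoyl]oxy}-2-methoxy-6-methylbenzoate | C=CCOC(=O)c1c(C)cc(OC(=O)c2c(C)cc(OCc3ccccc3)cc2OCc2ccccc2)cc1OC | intermediate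
12 | 4-{[2,4-bis(benzyloxy)-6-methylbenzoyl]oxy}-2-methoxy-6-methylbenzoic acid | OC(=O)c1c(C)cc(OC(=O)c2c(C)cc(OCc3ccccc3)cc2OCc2ccccc2)cc1OC | intermediate
13 | methyl 4-(benzyloxy)-2-hydroxy-6-methylbenzoate | COC(=O)c1c(C)cc(OCc2ccccc2)cc1O | intermediate (not isolated)
14 | methyl 4-(benzyloxy)-2-methoxy-6-methylbenzoate | COC(=O)c1c(C)cc(OCc2ccccc2)cc1OC | intermediate
15 | methyl 4-hydroxy-2-methoxy-6-methylbenzoate | COC(=O)c1c(C)cc(O)cc1OC | intermediate
16 | methyl 4-[(4-{[2,4-bis(benzyloxy)-6-methylbenzoyl]oxy}-2-methoxy-6-methylbenzoyl)oxy]-2-methoxy-6-methylbenzoate | COC(=O)c1c(C)cc(OC(=O)c2c(C)cc(OC(=O)c3c(C)cc(OCc4ccccc4)cc3OCc5ccccc5)cc2OC)cc1OC | intermediate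
17 | methyl 4-({4-[(2,4-dihydroxy-6-methylbenzoyl)oxy]-2-methoxy-6-methylbenzoyl}oxy)-2-methoxy-6-methylbenzoate (CNP0514431.0) | COC(=O)c1c(C)cc(OC(=O)c2c(C)cc(OC(=O)c3c(C)cc(O)cc3O)cc2OC)cc1OC | target

## Step count and risk assessment

Total step count: 11. Longest linear sequence: 8 steps (5 through steps 2, 3, 4, 5, 6, 7, 10 and 11 to 17); the branch from 1 is 7 steps.

Least certain steps:

Step 1 (key step). The most likely failure is stalling at the Michael adduct with retro-Michael reversal, together with reversible conjugate addition of allyloxide to 2 that ties up base. At higher temperature, loss of ester integrity (exchange with liberated methanol, or Carroll-type rearrangement of the allyl keto ester) is also possible. Fallback, from 2 back to 4: 2 would be condensed with commercial methyl acetoacetate (COC(=O)CC(C)=O) under NaOMe in methanol, the all-methyl form of the same annulation in which no ester exchange can matter, to give methyl 6-methyl-2,4-dioxocyclohexane-1-carboxylate F1. The allyl ester would then be introduced afterwards by keto ester transesterification of F1 in allyl alcohol-toluene with removal of methanol, arriving at 4.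

Step 4. The most likely failure is loss of regiocontrol in the acylation of the ambident dione anion (attack through O2 or C3, or later O-to-C acyl migration), and hydrolysis of the vinylogous anhydride during isolation. Fallback, from 4 to 10, bypassing 9 and step 5: 4 would first be dehydrogenated with DDQ to allyl 2,4-dihydroxy-6-methylbenzoate F2. Its non-chelated 4-hydroxyl would then be acylated with 7 and (CF3CO)2O in toluene. Selectivity there rests on the hydrogen bond between the 2-hydroxyl and the ester, not on enol reactivity.

Step 5. The most likely failure is incomplete hydride abstraction from a ring that is not enolized enough, or competing oxidation at the benzylic ether positions on prolonged heating. Fallback, from 9 to 10: halogenation-dehydrohalogenation in place of hydride abstraction. The enolized keto ester carbon C1 of 9 would be brominated with N-bromosuccinimide in CH2Cl2 at 0 °C to allyl 4-{[2,4-bis(benzyloxy)-6-methylbenzoyl]oxy}-1-bromo-6-methyl-2-oxocyclohex-3-ene-1-carboxylate F3. Elimination of HBr across C1-C6 with DBU, followed by tautomerization of the dienone, would give 10.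

Step 6. The most likely failure is intermolecular acyl transfer from the aryl ester to the phenoxide during a slow alkylation of the hydrogen-bonded phenol. Fallback, from 4 to 11, with methylation before any aryl ester exists: 4 would be taken to F2 as in the fallback of step 4. F2 would then be alkylated at O4 with 4-methoxybenzyl chloride and K2CO3 to allyl 2-hydroxy-4-[(4-methoxybenzyl)oxy]-6-methylbenzoate F4. Methylation with MeI and K2CO3 would give allyl 2-methoxy-4-[(4-methoxybenzyl)oxy]-6-methylbenzoate F5. Oxidative removal of the 4-methoxybenzyl group with DDQ in wet CH2Cl2 would give allyl 4-hydroxy-2-methoxy-6-methylbenzoate F6. Acylation of F6 with 7 and (CF3CO)2O in toluene would arrive at 11.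

Step 10. The most likely failure is diversion of the acylium ion into Friedel-Crafts acylation of the electron-rich benzyloxy ring, or acid-induced loss of a benzyl group, rather than a lack of reactivity. Fallback, from 12 to 16, replacing the acidic acylium regime by addition-elimination under base: 12 would be converted with (COCl)2 and catalytic DMF to 4-{[2,4-bis(benzyloxy)-6-methylbenzoyl]oxy}-2-methoxy-6-methylbenzoyl chloride F7. F7 would be combined with 15 in CH2Cl2 with Et3N and catalytic 4-(dimethylamino)pyridine to give 16.

## Further compounds

F1 | step 1 | methyl 6-methyl-2,4-dioxocyclohexane-1-carboxylate (racemic) | CC1CC(=O)CC(=O)C1C(=O)OC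
F2 | step 4 | allyl 2,4-dihydroxy-6-methylbenzoate | C=CCOC(=O)c1c(C)cc(O)cc1O
F3 | step 5 | allyl 4-{[2,4-bis(benzyloxy)-6-methylbenzoyl]oxy}-1-bromo-6-methyl-2-oxocyclohex-3-ene-1-carboxylate (racemic) | C=CCOC(=O)C1(Br)C(C)CC(OC(=O)c2c(C)cc(OCc3ccccc3)cc2OCc2ccccc2)=CC1=O
F4 | step 6 | allyl 2-hydroxy-4-[(4-methoxybenzyl)oxy]-6-methylbenzoate | C=CCOC(=O)c1c(C)cc(OCc2ccc(OC)cc2)cc1O
F5 | step 6 | allyl 2-methoxy-4-[(4-methoxybenzyl)oxy]-6-methylbenzoate | C=CCOC(=O)c1c(C)cc(OCc2ccc(OC)cc2)cc1OC
F6 | step 6 | allyl 4-hydroxy-2-methoxy-6-methylbenzoate | C=CCOC(=O)c1c(C)cc(O)cc1OC
F7 | step 10 | 4-{[2,4-bis(benzyloxy)-6-methylbenzoyl]oxy}-2-methoxy-6-methylbenzoyl chloride | ClC(=O)c1c(C)cc(OC(=O)c2c(C)cc(OCc3ccccc3)cc2OCc2ccccc2)cc1OC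
A1 | alternative 1 | 1-fluoro-3-methoxy-5-(triisopropylsilyloxy)benzene | COc1cc(F)cc(O[Si](C(C)C)(C(C)C)C(C)C)c1
A2 | alternative 1 | 3-methoxy-5-(triisopropylsilyloxy)benzyne | COC1=CC(O[Si](C(C)C)(C(C)C)C(C)C)=CC#C1
A3 | alternative 1 | methyl 2-methoxy-6-methyl-4-(triisopropylsilyloxy)benzoate | COC(=O)c1c(C)cc(O[Si](C(C)C)(C(C)C)C(C)C)cc1OC
A4 | alternative 2 | methyl 4-(but-2-ynoyloxy)-2-methoxy-6-methylbenzoate | COC(=O)c1c(C)cc(OC(=O)C#CC)cc1OC
A5 | alternative 2 | 1,1-dimethoxy-3-(trimethylsilyloxy)buta-1,3-diene | COC(OC)=CC(=C)O[Si](C)(C)C
A6 | alternative 2 | methyl 4-[(4-hydroxy-2-methoxy-6-methylbenzoyl)oxy]-2-methoxy-6-methylbenzoate | COC(=O)c1c(C)cc(OC(=O)c2c(C)cc(O)cc2OC)cc1OC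
A7 | alternative 3 | 4-iodo-3-methoxy-5-methylphenyl 2,4-bis(benzyloxy)-6-methylbenzoate | COc1cc(OC(=O)c2c(C)cc(OCc3ccccc3)cc2OCc2ccccc2)cc(C)c1I
A8 | alternative 3 | carbon monoxide | [C-]#[O+]
A9 | alternative 3 | ring C di-O-benzyl ether of the target (identical with 16) | COC(=O)c1c(C)cc(OC(=O)c2c(C)cc(OC(=O)c3c(C)cc(OCc4ccccc4)cc3OCc5ccccc5)cc2OC)cc1OC
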